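**Septeremophilane G: synthesis proposal built on a dearomatising ring A closure at the quaternary carbon**

## Analysis of the target

Septeremophilane G (22) is a trinor-eremophilane with a twelve-carbon bicyclic core. Ring A (C1 methylene, C2 carbinol, C3 acyloxy carbon, C4 CHMe, C5, C10) is fused to ring B (C5, C6=C7, C8=O, C9=C10), a cross-conjugated cyclohexadienone whose C7 bears an enolic hydroxyl (a diosphenol). The C3 oxygen is esterified with (2E,4E,6S)-6-methylocta-2,4-dienoic acid.

Ring A carries four contiguous stereocentres, C2 (R), C3 (R), C4 (R) and C5 (S). The C5 methyl is axial on ring A, the C4 methyl is cis to it and equatorial, the C3 acyloxy group is cis to both methyls and axial (syn-axial to the C5 methyl), and the C2 hydroxyl is trans to the C3 oxygen and also axial. The fifth stereocentre, C6' of the side chain, is remote and comes from an α-branched aldehyde that racemises easily.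

The sensitive groups are the diosphenol (acidic, air-sensitive in base), the dienone (prone to dienone–phenol rearrangement in strong acid), the dienoate (nucleophiles, base-induced isomerisation) and the free C2 hydroxyl next to the ester (acyl migration). The main difficulty is the quaternary C5 joined to the tertiary C4 with cis methyls, inside a ring with two differentiated oxygens, next to a ring B that offers no carbonyl handle for a classical annulation.

The strategy rests on one feature: ring B is a 4,4-disubstituted cyclohexa-2,5-dienone with the quaternary C5 para to the C8 carbonyl. It is therefore a masked 3-alkyl-4-methylphenol, and the C4–C5 bond of ring A can be made by attack of a C4 nucleophile on the para carbon of the oxidised phenol, where the C5 methyl prevents rearomatisation.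

## Retrosynthetic reasoning

**22 from 21.** The last operation only removes the two silyl groups on the C2 oxygen and the C7 enol oxygen. Both hydroxyls would compete with C3 in the acylation, so they stay masked by the same silyl type and are released together under mildly acidic fluoride. The trans-diaxial 2,3-arrangement cannot form the five-membered orthoester needed for acyl migration.

**21 from 15 and 19.** The C3–O acyl bond is cut so that the dienoate, which would not survive hydride or alkaline peroxide, arrives late. Acid 19 carries the remote stereocentre and both E double bonds. It is traced through ester 18 to aldehyde 17 by cutting the C4'=C5' double bond (phosphonate olefination), and 17 to the chiral-pool alcohol 16.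

**15 from 12 via 14 and 13.** The C7 oxygen is traced back to the C6=C7 double bond of a plain dienone. A nucleophilic epoxidation can tell C6=C7 (β-carbon is a CH) from C9=C10 (β-carbon fully substituted), and the epoxy ketone 13 isomerises to diosphenol 14, which is silylated on the enol oxygen to 15.

**12 from 11.** The C3 carbinol comes from a C3 ketone, which is exactly what a C4 enol nucleophile leaves behind. The forward reduction has to spare the dienone and deliver hydride to the face of C3 that is not covered by the axial C5 methyl.

**11 from 10 (C4–C5).** This cut removes the quaternary centre, the vicinal methyl relationship and ring A in one stroke and turns ring B into a flat phenol. Cutting C1–C10 or C5–C10 instead would leave the C4–C5 bond to be made without the help of aromatic reactivity. Forward, a trivalent iodine oxidant has to turn the phenol of 10 into an electrophile at its para carbon, and the tethered (Z)-silyl enol ether has to add there through C4 rather than at the ortho carbon C9.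

**10 from 8 via 9.** The enol ether is the (Z)-silyl enol ether of ethyl ketone 8. The phenol is kept as an allyl ether until after enol silylation, because a free phenol would be silylated by the triflate and the enol ether would not survive acidic, fluoride or hydrogenolytic deprotection.

**8 from 2 and 3.** The C3–C4 bond is cut to Weinreb amide 7 (from ester 6) and a two-carbon organomagnesium reagent. The C1–C10 bond is cut to aryl Grignard reagent 4 and glycidic ester 3, whose stereocentre becomes C2 and whose ester carbon becomes C3, so no redox adjustment of the chain is needed. Hydroxy ester 5 is the direct product. 2 is the allyl ether of commercial phenol 1.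

## Alternatives that were turned down

**Alternative 1:** Ring A would be bought from the chiral pool as (−)-quinic acid (A1) and degraded to the 2-methyl enone A2, in which the C2 and C3 oxygens are already present as a trans-diol held in a bis-ketal. The key step is a one-flask vicinal difunctionalisation: a methylcuprate adds to C4, and the C5 enolate is trapped with a but-2-ynyl halide to give A3. It forms C4–CH3 and C5–C6 but closes no ring.
- For it: both carbinol centres and the absolute configuration come from the pool. The anti-selective conjugate addition and alkylation fix the cis methyls by a well-understood substrate bias. No late C3 reduction is needed.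
- Where it is stronger: the C2/C3/C4/C5 stereochemistry is more secure than in the chosen route, which relays C2 to C5 through a conformational preference.
- Against it: the passage from A1 to A2 consumes many steps. Ring B must still be annulated from the butynyl chain and the C10 ketone (alkyne hydration with a regiochemical question, then aldol condensation), and then oxidised twice (second double bond, C7 oxygen). The two secondary hydroxyls released from the bis-ketal must be told apart before acylation.
- Comparison: the chosen strategy gives up the purchased diol but obtains ring B at the dienone oxidation level in the same step that closes ring A, from a precursor reached in six steps.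

**Alternative 2:** Ring A is cut at C3–C4 and C5–C10 into tiglaldehyde (A4) and the 1-acetoxy-4-silyloxybutadiene A5. A chiral-Lewis-acid-catalysed Diels–Alder reaction would give cyclohexene A6 with the C3 acetate, a C10 silyl ether, the cis C4/C5 methyls and a C6 aldehyde.
- For it: two C–C bonds, ring A and four stereocentres arise in one catalytic asymmetric step from very simple partners. The cis methyls follow stereospecifically from the dienophile geometry.
- Where it is stronger: bond economy for ring A, and independence from the chiral pool.
- Against it: A4 is α,β-disubstituted and a sluggish dienophile that must form a quaternary centre. A5 is acid-labile and has two competing donor groups, so regiocontrol rests on the small difference between acyloxy and silyloxy. Endo/exo control with α-methyl enals is unreliable. A6 has no C2 oxygen and no ring B; C7–C9 must be added, and the C10 stereocentre is made only to be destroyed.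
- Comparison: the post-cycloaddition sequence would be clearly longer than the six steps that follow the key step here.

**Alternative 3:** Ring A is cut at C1–C10. Ring B is made first as the 4,4-disubstituted cyclohexadienone A7, which carries the complete C1–C4 chain ending in a primary iodide. A tin hydride chain reaction generates the C1 radical, which adds 6-exo to C10 of one enone arm and gives the cis-fused enone A8.
- For it: radical conjugate additions of this kind are tolerant and predictable.
- Where it is stronger: the C3 configuration is fixed before ring closure, so no late hydride selectivity is needed, and there is no ortho/para question.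
- Against it: the difficult C4–C5 bond is not made by the key step and must be forged earlier without the help of a ring. The C2/C3/C4 triad must be assembled acyclically. The two enone arms of A7 are diastereotopic and are differentiated only by the C4 substituents. A8 has lost the C9=C10 unsaturation, which has to be restored by dehydrogenation before C7 can be oxygenated. Tin is used stoichiometrically.
- Comparison: the chosen route uses the same dearomatisation logic, but the dearomatisation itself closes ring A and ring B stays at the dienone level.

Key step: step 7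

## Route

Remarks:
- Locants C1–C10 for the bicyclic compounds are those of the target core defined in the analysis; primed locants belong to the acyl chain.
- Methyl (R)-glycidate 3 and (S)-2-methylbutan-1-ol 16 are taken to be commercially available in high enantiomeric purity.
- Epoxide 13 is drawn as the isomer with the oxygen anti to the C5 methyl; both of its new centres are erased in step 10.

Step 1
Reactants: 1 3-bromo-4-methylphenol
Product: 2 2-bromo-1-methyl-4-(prop-2-en-1-yloxy)benzene
Conditions: allyl bromide, K2CO3, acetone, reflux
Reagents that add atoms: allyl bromide, C=CCBr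
Why: Williamson O-alkylation of the phenoxide; the allyl ether tolerates magnesium, Grignard reagents and silyl triflates and can later be removed by zerovalent palladium under neutral conditions.

Step 2
Reactants: 2 2-bromo-1-methyl-4-(prop-2-en-1-yloxy)benzene; 3 methyl (2R)-oxirane-2-carboxylate
Product: 5 methyl (2R)-2-hydroxy-3-[2-methyl-5-(prop-2-en-1-yloxy)phenyl]propanoate, via aryl Grignard reagent 4 (not isolated)
Conditions: Mg, THF, rt; then CuI (10 mol %), 3, THF, −40 → −20 °C
Reagents that add atoms: magnesium, [Mg] (atoms kept only in 4)
Why: Copper-catalysed Grignard opening of a glycidic ester at its unsubstituted epoxide carbon, a known route to 3-aryl-2-hydroxypropanoates; at low temperature the SN2 opening outruns addition to the ester. The stereocentre of 3 is not touched and becomes C2 (R); the new bond is C10–C1.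

Step 3
Reactants: 5 methyl (2R)-2-hydroxy-3-[2-methyl-5-(prop-2-en-1-yloxy)phenyl]propanoate
Product: 6 methyl (2R)-2-[(tert-butyldimethylsilyl)oxy]-3-[2-methyl-5-(prop-2-en-1-yloxy)phenyl]propanoate
Conditions: TBSCl, imidazole, DMF, rt
Reagents that add atoms: tert-butyldimethylsilyl chloride, CC(C)(C)[Si](C)(C)Cl
Why: Standard silylation of a secondary alcohol; the TBS ether lasts to the final step and its bulk later biases the ring closure.

Step 4
Reactants: 6 methyl (2R)-2-[(tert-butyldimethylsilyl)oxy]-3-[2-methyl-5-(prop-2-en-1-yloxy)phenyl]propanoate
Product: 8 (2R)-2-[(tert-butyldimethylsilyl)oxy]-1-[2-methyl-5-(prop-2-en-1-yloxy)phenyl]pentan-3-one, via Weinreb amide 7 (not isolated)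
Conditions: MeNH(OMe)·HCl, iPrMgCl, THF, −20 °C; then EtMgBr, 0 °C
Reagents that add atoms: N,O-dimethylhydroxylamine hydrochloride, CNOC.Cl (atoms kept only in 7); ethylmagnesium bromide, CC[Mg]Br
Why: Ester-to-Weinreb-amide exchange with the magnesium amide, then Grignard addition, which stops at the ketone because the chelated tetrahedral intermediate is stable until work-up. α-Silyloxy Weinreb amides are known to give ethyl ketones without epimerisation; the step forms C3–C4.

Step 5
Reactants: 8 (2R)-2-[(tert-butyldimethylsilyl)oxy]-1-[2-methyl-5-(prop-2-en-1-yloxy)phenyl]pentan-3-one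
Product: 9 2-{(2R,3Z)-2,3-bis[(tert-butyldimethylsilyl)oxy]pent-3-en-1-yl}-1-methyl-4-(prop-2-en-1-yloxy)benzene
Conditions: TBSOTf, Et3N, CH2Cl2, −78 → 0 °C
Reagents that add atoms: tert-butyldimethylsilyl trifluoromethanesulfonate, CC(C)(C)[Si](C)(C)OS(=O)(=O)C(F)(F)F
Why: Soft enolisation with silyl triflate and amine removes a proton from the unhindered ethyl CH2 and not from the silyloxy-bearing C2, so C2 keeps its configuration. Ethyl ketones with a branched α' substituent give the (Z)-enol ether (methyl cis to the silyloxy group), which avoids allylic 1,3-strain; a TBS enol ether is chosen over TMS for stability in the next two steps.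

Step 6
Reactants: 9 2-{(2R,3Z)-2,3-bis[(tert-butyldimethylsilyl)oxy]pent-3-en-1-yl}-1-methyl-4-(prop-2-en-1-yloxy)benzene
Product: 10 3-{(2R,3Z)-2,3-bis[(tert-butyldimethylsilyl)oxy]pent-3-en-1-yl}-4-methylphenol
Conditions: Pd(PPh3)4 (cat.), morpholine, THF, rt
Reagents that add atoms: none
Why: Tsuji–Trost deallylation: zerovalent palladium ionises the aryl allyl ether and morpholine captures the allyl group. The aprotic, nearly neutral medium leaves the bulky TBS enol ether intact, which acid or fluoride would cleave.

Step 7
Reactants: 10 3-{(2R,3Z)-2,3-bis[(tert-butyldimethylsilyl)oxy]pent-3-en-1-yl}-4-methylphenol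
Product: 11 (4aR,5R,7R)-7-[(tert-butyldimethylsilyl)oxy]-4a,5-dimethyl-4a,5,7,8-tetrahydronaphthalene-2,6-dione
Conditions: PhI(OAc)2, (CF3)2CHOH/CH2Cl2, −10 → 0 °C
Reagents that add atoms: none
Why: The phenol exchanges a ligand at trivalent iodine and loss of PhI leaves a phenoxonium-type cation (or its aryloxyiodane equivalent), whose para carbon C5 is attacked by the nucleophilic β-carbon C4 of the enol ether; the silyloxocarbenium ion then gives up its silyl group to acetate and becomes the C3 ketone. The closest known reaction type is the hypervalent-iodine-mediated dearomatising C–C bond formation of para-substituted phenols with allylsilanes and silyl enol ethers in fluorinated alcohols, including tethered cases. Ring A closes in a six-membered mode that is endo with respect to the enol ether double bond (C3 and C4 both end up in the ring), through a chair-like array in which the enol ether lies over the C5–C10 edge of the arene. C4 is set by the enol ether geometry: in the (Z)-isomer the methyl is trans to C2, so it becomes the equatorial substituent anti to the C2–C3 ring bond, and because the C5 methyl is necessarily axial on ring A (C6 must stay in the plane of ring B) the two methyls come out cis. C5 is set relative to C2: only attack on one face of the arene lets the C2 silyloxy group stand pseudoaxial and escape allylic 1,2-strain with the silyloxy group on C3, which places the C2 oxygen trans to the C5 methyl as in 22. The step needs para rather than ortho closure (C9 is also reachable through a six-membered ring and would rearomatise); the para carbon carries the larger share of the positive charge, is stabilised by its methyl group, lies away from the bulky iodine-bound oxygen, and cannot rearomatise once bonded. The non-nucleophilic, strongly ionising solvent keeps external nucleophiles away from the cation, and the phenol reacts at iodine faster than the hindered enol ether is oxidised or protonated.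

Step 8
Reactants: 11 (4aR,5R,7R)-7-[(tert-butyldimethylsilyl)oxy]-4a,5-dimethyl-4a,5,7,8-tetrahydronaphthalene-2,6-dione
Product: 12 (4aR,5R,6R,7R)-7-[(tert-butyldimethylsilyl)oxy]-6-hydroxy-4a,5-dimethyl-5,6,7,8-tetrahydronaphthalen-2(4aH)-one
Conditions: NaBH4, MeOH/CH2Cl2, −78 °C
Reagents that add atoms: none
Why: At low temperature borohydride reduces the saturated, inductively activated α-silyloxy ketone much faster than the cross-conjugated dienone carbonyl, as in the classic selective reductions of enediones. The axial trajectory at C3 is syn-axial to the C5 methyl, so hydride should enter equatorially from the face of the C2 oxygen and give the axial C3 alcohol (R), trans to the C2 silyl ether and cis to both methyls.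

Step 9
Reactants: 12 (4aR,5R,6R,7R)-7-[(tert-butyldimethylsilyl)oxy]-6-hydroxy-4a,5-dimethyl-5,6,7,8-tetrahydronaphthalen-2(4aH)-one
Product: 13 6,7-epoxide of 12 (target locants; (2R,3R,4R,5R,6R,7R), epoxide oxygen anti to the C5 methyl, C9=C10–C8=O enone retained)
Conditions: H2O2 (30%), NaOH (cat.), MeOH, 0 °C → rt
Reagents that add atoms: hydrogen peroxide, OO
Why: Weitz–Scheffer nucleophilic epoxidation; hydroperoxide adds to C6, the β-CH of the less substituted enone arm, and not to the fully substituted C10, as cross-conjugated 1,4-dien-3-ones are epoxidised only at their disubstituted double bond. Attack anti to the C5 methyl is expected, but the configuration is of no consequence.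

Step 10
Reactants: 13 6,7-epoxide of 12
Product: 14 (4aS,5R,6R,7R)-7-[(tert-butyldimethylsilyl)oxy]-3,6-dihydroxy-4a,5-dimethyl-5,6,7,8-tetrahydronaphthalen-2(4aH)-one
Conditions: KOH, H2O/(CH3)3COH (degassed), rt → 40 °C
Reagents that add atoms: water, O (as hydroxide; its oxygen ends at C7 while the former epoxide oxygen leaves from C6)
Why: Base-mediated isomerisation of a cyclic α,β-epoxy ketone to a diosphenol: hydroxide opens the epoxide (either regiochemistry gives the same 6,7-dihydroxy ketone) and E1cB loss of the C6 hydroxyl leaves the enolised 1,2-diketone, which can enolise only toward C6. Air is excluded because the diosphenolate autoxidises.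

Step 11
Reactants: 14 (4aS,5R,6R,7R)-7-[(tert-butyldimethylsilyl)oxy]-3,6-dihydroxy-4a,5-dimethyl-5,6,7,8-tetrahydronaphthalen-2(4aH)-one
Product: 15 (4aS,5R,6R,7R)-3,7-bis[(tert-butyldimethylsilyl)oxy]-6-hydroxy-4a,5-dimethyl-5,6,7,8-tetrahydronaphthalen-2(4aH)-one
Conditions: TBSCl, imidazole, DMF, 0 °C
Reagents that add atoms: tert-butyldimethylsilyl chloride, CC(C)(C)[Si](C)(C)Cl
Why: The acidic enol hydroxyl of the diosphenol is silylated far faster than the axial C3 hydroxyl, which is flanked by the C4 methyl and the C2 silyl ether and is syn-axial to the C5 methyl; this leaves C3–OH as the only free hydroxyl.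

Step 12
Reactants: 16 (2S)-2-methylbutan-1-ol
Product: 18 ethyl (2E,4E,6S)-6-methylocta-2,4-dienoate, via (2S)-2-methylbutanal 17 (not isolated)
Conditions: (COCl)2, DMSO, iPr2NEt, CH2Cl2, −78 °C; then (EtO)2P(O)CH2CH=CHCO2Et, LiN(SiMe3)2, THF, −78 → 0 °C
Reagents that add atoms: triethyl 4-phosphonocrotonate, CCOC(=O)/C=C/CP(=O)(OCC)OCC
Why: Swern oxidation at −78 °C with a hindered amine gives the configurationally labile aldehyde, whose cold-washed solution is used at once without concentration. The Horner–Wadsworth–Emmons reaction of the vinylogous phosphonate anion forms C4'=C5' with E preference, and the C2'=C3' geometry is carried in the reagent.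

Step 13
Reactants: 18 ethyl (2E,4E,6S)-6-methylocta-2,4-dienoate
Product: 19 (2E,4E,6S)-6-methylocta-2,4-dienoic acid
Conditions: LiOH, THF/MeOH/H2O, rt; then aq HCl
Reagents that add atoms: water, O (as hydroxide)
Why: Plain saponification; the C6' hydrogen is too remote from the carbonyl to be removed by hydroxide, so configuration and double-bond geometry are kept.

Step 14
Reactants: 15 (4aS,5R,6R,7R)-3,7-bis[(tert-butyldimethylsilyl)oxy]-6-hydroxy-4a,5-dimethyl-5,6,7,8-tetrahydronaphthalen-2(4aH)-one; 19 (2E,4E,6S)-6-methylocta-2,4-dienoic acid
Product: 21 (1R,2R,3R,8aS)-3,7-bis[(tert-butyldimethylsilyl)oxy]-1,8a-dimethyl-6-oxo-1,2,3,4,6,8a-hexahydronaphthalen-2-yl (2E,4E,6S)-6-methylocta-2,4-dienoate, via mixed anhydride 20 (not isolated)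
Conditions: 2,4,6-Cl3C6H2COCl, Et3N, THF, rt; then 15, DMAP, toluene, rt → 40 °C
Reagents that add atoms: 2,4,6-trichlorobenzoyl chloride, O=C(Cl)c1c(Cl)cc(Cl)cc1Cl (atoms kept only in 20)
Why: Yamaguchi esterification; the acylpyridinium ion formed from the mixed anhydride and DMAP is reactive enough for a hindered axial secondary alcohol, and C3–OH is the only free hydroxyl. The C3 configuration is not touched.

Step 15
Reactants: 21 (1R,2R,3R,8aS)-3,7-bis[(tert-butyldimethylsilyl)oxy]-1,8a-dimethyl-6-oxo-1,2,3,4,6,8a-hexahydronaphthalen-2-yl (2E,4E,6S)-6-methylocta-2,4-dienoate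
Product: 22 septeremophilane G, (1R,2R,3R,8aS)-3,7-dihydroxy-1,8a-dimethyl-6-oxo-1,2,3,4,6,8a-hexahydronaphthalen-2-yl (2E,4E,6S)-6-methylocta-2,4-dienoate
Conditions: HF·pyridine, pyridine/THF, 0 °C → rt
Reagents that add atoms: none
Why: Buffered hydrogen fluoride cleaves the enol silyl ether and the secondary silyl ether without touching the dienoate or the dienone. The C2 hydroxyl and the C3 ester are trans-diaxial and cannot reach the cyclic orthoester needed for acyl migration.

## Compound list

1 | 3-bromo-4-methylphenol | Cc1ccc(O)cc1Br | starting material
2 | 2-bromo-1-methyl-4-(prop-2-en-1-yloxy)benzene | Cc1ccc(OCC=C)cc1Br | intermediate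
3 | methyl (2R)-oxirane-2-carboxylate (methyl (R)-glycidate) | COC(=O)[C@H]1CO1 | starting material
4 | [2-methyl-5-(prop-2-en-1-yloxy)phenyl]magnesium bromide | Cc1ccc(OCC=C)cc1[Mg]Br | intermediate (not isolated)
5 | methyl (2R)-2-hydroxy-3-[2-methyl-5-(prop-2-en-1-yloxy)phenyl]propanoate | Cc1ccc(OCC=C)cc1C[C@@H](O)C(=O)OC | intermediate
6 | methyl (2R)-2-[(tert-butyldimethylsilyl)oxy]-3-[2-methyl-5-(prop-2-en-1-yloxy)phenyl]propanoate | Cc1ccc(OCC=C)cc1C[C@@H](O[Si](C)(C)C(C)(C)C)C(=O)OC | intermediate
7 | (2R)-2-[(tert-butyldimethylsilyl)oxy]-N-methoxy-N-methyl-3-[2-methyl-5-(prop-2-en-1-yloxy)phenyl]propanamide | Cc1ccc(OCC=C)cc1C[C@@H](O[Si](C)(C)C(C)(C)C)C(=O)N(C)OC | intermediate (not isolated)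
8 | (2R)-2-[(tert-butyldimethylsilyl)oxy]-1-[2-methyl-5-(prop-2-en-1-yloxy)phenyl]pentan-3-one | Cc1ccc(OCC=C)cc1C[C@@H](O[Si](C)(C)C(C)(C)C)C(=O)CC | intermediate
9 | 2-{(2R,3Z)-2,3-bis[(tert-butyldimethylsilyl)oxy]pent-3-en-1-yl}-1-methyl-4-(prop-2-en-1-yloxy)benzene | Cc1ccc(OCC=C)cc1C[C@@H](O[Si](C)(C)C(C)(C)C)/C(O[Si](C)(C)C(C)(C)C)=C/C | intermediate
10 | 3-{(2R,3Z)-2,3-bis[(tert-butyldimethylsilyl)oxy]pent-3-en-1-yl}-4-methylphenol | Cc1ccc(O)cc1C[C@@H](O[Si](C)(C)C(C)(C)C)/C(O[Si](C)(C)C(C)(C)C)=C/C | intermediate (precursor of the key step)
11 | (4aR,5R,7R)-7-[(tert-butyldimethylsilyl)oxy]-4a,5-dimethyl-4a,5,7,8-tetrahydronaphthalene-2,6-dione (C3 ketone, C2 silyl ether, cis C4/C5 methyls) | O=C1[C@H](O[Si](C)(C)C(C)(C)C)CC2=CC(=O)C=C[C@]2(C)[C@H]1C | intermediate (product of the key step)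
12 | (4aR,5R,6R,7R)-7-[(tert-butyldimethylsilyl)oxy]-6-hydroxy-4a,5-dimethyl-5,6,7,8-tetrahydronaphthalen-2(4aH)-one | O[C@H]1[C@H](O[Si](C)(C)C(C)(C)C)CC2=CC(=O)C=C[C@]2(C)[C@H]1C | intermediate
13 | 6,7-epoxide of 12 (target locants; oxygen anti to the C5 methyl) | O[C@H]1[C@H](O[Si](C)(C)C(C)(C)C)CC2=CC(=O)[C@@H]3O[C@@H]3[C@]2(C)[C@H]1C | intermediate
14 | (4aS,5R,6R,7R)-7-[(tert-butyldimethylsilyl)oxy]-3,6-dihydroxy-4a,5-dimethyl-5,6,7,8-tetrahydronaphthalen-2(4aH)-one | O[C@H]1[C@H](O[Si](C)(C)C(C)(C)C)CC2=CC(=O)C(O)=C[C@]2(C)[C@H]1C | intermediate
15 | (4aS,5R,6R,7R)-3,7-bis[(tert-butyldimethylsilyl)oxy]-6-hydroxy-4a,5-dimethyl-5,6,7,8-tetrahydronaphthalen-2(4aH)-one | O[C@H]1[C@H](O[Si](C)(C)C(C)(C)C)CC2=CC(=O)C(O[Si](C)(C)C(C)(C)C)=C[C@]2(C)[C@H]1C | intermediate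
16 | (2S)-2-methylbutan-1-ol | CC[C@H](C)CO | starting material
17 | (2S)-2-methylbutanal | CC[C@H](C)C=O | intermediate (not isolated)
18 | ethyl (2E,4E,6S)-6-methylocta-2,4-dienoate | CC[C@H](C)/C=C/C=C/C(=O)OCC | intermediate
19 | (2E,4E,6S)-6-methylocta-2,4-dienoic acid | CC[C@H](C)/C=C/C=C/C(=O)O | intermediate
20 | (2E,4E,6S)-6-methylocta-2,4-dienoic 2,4,6-trichlorobenzoic anhydride | CC[C@H](C)/C=C/C=C/C(=O)OC(=O)c1c(Cl)cc(Cl)cc1Cl | intermediate (not isolated)
21 | (1R,2R,3R,8aS)-3,7-bis[(tert-butyldimethylsilyl)oxy]-1,8a-dimethyl-6-oxo-1,2,3,4,6,8a-hexahydronaphthalen-2-yl (2E,4E,6S)-6-methylocta-2,4-dienoate | CC[C@H](C)/C=C/C=C/C(=O)O[C@H]1[C@H](O[Si](C)(C)C(C)(C)C)CC2=CC(=O)C(O[Si](C)(C)C(C)(C)C)=C[C@]2(C)[C@H]1C | intermediate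
22 | septeremophilane G | CC[C@H](C)/C=C/C=C/C(=O)O[C@H]1[C@H](O)CC2=CC(=O)C(O)=C[C@]2(C)[C@H]1C | target

## Step count and least certain steps

Total step count: 15. Longest linear sequence: 13 (steps 1–11, 14, 15); steps 12 and 13 make the side-chain acid.

**Step 7 (key step).**
- Most likely failure: closure at the ortho carbon C9 followed by rearomatisation, since that ring is also six-membered.
- Other failure modes: loss of the enol ether by protonation in the acidic medium before it can cyclise; capture of the cation at C5 by acetate or solvent; and weak face selection, because the electronic preference of an attacked enol ether for an in-plane allylic C–O bond works against the allylic 1,2-strain argument.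
- Fallback (sets out from 10, returns to 11): the polarity of the C4–C5 bond formation is reversed.
 - Bromination of the enol ether of 10 with N-bromosuccinimide (THF, −78 °C) would give 3-[(2R)-4-bromo-2-(tert-butyldimethylsilyloxy)-3-oxopentyl]-4-methylphenol F1 as a mixture at C4.
 - The potassium phenoxide of F1 (KOC(CH3)3, (CH3)3COH/THF, high dilution) would close ring A by intramolecular para-C-alkylation, a known alkylative dearomatisation. O-alkylation cannot compete within the molecule because the tether cannot reach the oxygen.
 - The C4 epimers are expected to converge on the equatorial, cis-configured methyl of 11 through the C3 enolate. Exposure of the C2 centre to base is the price of this variant.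

**Step 10.**
- Most likely failure: retro-aldol cleavage of the β-hydroxy ketone formed on epoxide opening, benzilic-acid-type ring contraction of the diketone tautomer, or oxidative degradation of the diosphenolate.
- Fallback (sets out from 12, returns to 14): the C7 oxygen is introduced by enolate oxidation instead of through the epoxide.
 - Hydrogenation with RhCl(PPh3)3/H2 saturates only the disubstituted C6=C7 bond and gives the 6,7-dihydro enone F2.
 - Kinetic deprotonation at C7 (LiN(SiMe3)2, two equivalents, −78 °C, the first consumed by the C3 hydroxyl) and oxidation of the enolate with 2-(phenylsulfonyl)-3-phenyloxaziridine gives the 7-hydroxy enone F3.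
 - Cu(OAc)2 in MeOH under air oxidises the α-ketol to the 1,2-diketone, which enolises to 14.

**Step 8.**
- Most likely failure: poor facial selectivity, because the polar preference for hydride attack anti to the axial C2–O bond opposes the steric block by the C5 methyl. Partial reduction of the dienone carbonyl is a lesser risk.
- Fallback (sets out from 11, returns to 12): the reduction is made intramolecular.
 - HF·pyridine removes the silyl group to give the α-hydroxy ketone F4.
 - Me4NBH(OAc)3 in AcOH/MeCN (Saksena–Evans reduction) binds to the C2 hydroxyl and delivers hydride to C3 from that face, giving the trans-diol F5 without touching the dienone.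
 - TBSCl/imidazole at low temperature silylates the less hindered C2 hydroxyl and returns 12.

**Step 14.**
- Most likely failure: acylation of the hindered axial C3 hydroxyl is too slow, and under forcing conditions the dienoyl group deconjugates or loses its E geometry through ketene formation or conjugate addition of DMAP.
- Fallback (sets out from 15, returns to 21): a small acyl group is attached first and the diene is built on it.
 - 15 is esterified with diethylphosphonoacetic acid (DCC, DMAP) to give the phosphonoacetate F6.
 - A Horner–Wadsworth–Emmons reaction under Masamune–Roush conditions (LiCl, iPr2NEt, MeCN) with (2E,4S)-4-methylhex-2-enal F7, itself made from 17 by Wittig reaction with Ph3P=CHCHO, forms the C2'=C3' bond and gives 21.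

**Step 6.**
- Most likely failure: transfer of the enol silyl group to the liberated phenoxide, or C-allylation of the enol ether by the allylpalladium intermediate.
- Fallback (sets out from 8, returns to 10): the order of deallylation and enol silylation is reversed.
 - 8 is deallylated under the same palladium conditions to the phenol ketone F8.
 - In one flask the phenol is masked with TMSCl/Et3N as the aryl trimethylsilyl ether F9, and the ketone is converted with TBSOTf/Et3N into the (Z)-enol ether F10.
 - Brief treatment with K2CO3 in MeOH at 0 °C removes only the far more labile aryl trimethylsilyl group and gives 10.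

## Further compounds

F1 | step 7 | 3-[(2R)-4-bromo-2-(tert-butyldimethylsilyloxy)-3-oxopentyl]-4-methylphenol (both C4 epimers) | Cc1ccc(O)cc1C[C@@H](O[Si](C)(C)C(C)(C)C)C(=O)C(C)Br
F2 | step 10 | 6,7-dihydro derivative of 12 (C9=C10–C8=O enone, C3 hydroxyl, C2 silyl ether) | O[C@H]1[C@H](O[Si](C)(C)C(C)(C)C)CC2=CC(=O)CC[C@]2(C)[C@H]1C
F3 | step 10 | 7-hydroxy derivative of F2 (C7 configuration not controlled) | O[C@H]1[C@H](O[Si](C)(C)C(C)(C)C)CC2=CC(=O)C(O)C[C@]2(C)[C@H]1C
F4 | step 8 | (4aR,5R,7R)-7-hydroxy-4a,5-dimethyl-4a,5,7,8-tetrahydronaphthalene-2,6-dione | O=C1[C@H](O)CC2=CC(=O)C=C[C@]2(C)[C@H]1C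
F5 | step 8 | (4aR,5R,6R,7R)-6,7-dihydroxy-4a,5-dimethyl-5,6,7,8-tetrahydronaphthalen-2(4aH)-one | O[C@H]1[C@H](O)CC2=CC(=O)C=C[C@]2(C)[C@H]1C
F6 | step 14 | C3 (diethoxyphosphoryl)acetate of 15 | CCOP(=O)(OCC)CC(=O)O[C@H]1[C@H](O[Si](C)(C)C(C)(C)C)CC2=CC(=O)C(O[Si](C)(C)C(C)(C)C)=C[C@]2(C)[C@H]1C
F7 | step 14 | (2E,4S)-4-methylhex-2-enal | CC[C@H](C)/C=C/C=O
F8 | step 6 | (2R)-2-[(tert-butyldimethylsilyl)oxy]-1-(5-hydroxy-2-methylphenyl)pentan-3-one | Cc1ccc(O)cc1C[C@@H](O[Si](C)(C)C(C)(C)C)C(=O)CC
F9 | step 6 | (2R)-2-[(tert-butyldimethylsilyl)oxy]-1-[2-methyl-5-(trimethylsilyloxy)phenyl]pentan-3-one | Cc1ccc(O[Si](C)(C)C)cc1C[C@@H](O[Si](C)(C)C(C)(C)C)C(=O)CC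
F10 | step 6 | aryl trimethylsilyl ether of 10 | Cc1ccc(O[Si](C)(C)C)cc1C[C@@H](O[Si](C)(C)C(C)(C)C)/C(O[Si](C)(C)C(C)(C)C)=C/C
A1 | alternative 1 | (−)-quinic acid | O=C(O)[C@]1(O)C[C@@H](O)[C@@H](O)[C@H](O)C1
A2 | alternative 1 | 2-methyl enone with the trans-diol as a butane-2,3-diyl bis-ketal | CC1=C[C@H]2O[C@](C)(OC)[C@@](C)(OC)O[C@@H]2CC1=O
A3 | alternative 1 | ring A ketone with cis C4/C5 methyls, quaternary C5 but-2-ynyl group and protected diol | CC#CC[C@]1(C)[C@@H](C)[C@H]2O[C@](C)(OC)[C@@](C)(OC)O[C@@H]2CC1=O
A4 | alternative 2 | tiglaldehyde, (E)-2-methylbut-2-enal | C/C=C(C)/C=O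
A5 | alternative 2 | (1E,3E)-1-acetoxy-4-(tert-butyldimethylsilyloxy)buta-1,3-diene | CC(=O)O/C=C/C=C/O[Si](C)(C)C(C)(C)C
A6 | alternative 2 | ring A cyclohexene with C3 acetate, C10 silyl ether, cis C4/C5 methyls and C6 aldehyde | CC(=O)O[C@H]1C=C[C@@H](O[Si](C)(C)C(C)(C)C)[C@](C)(C=O)[C@H]1C
A7 | alternative 3 | 4-methylcyclohexa-2,5-dienone carrying at C5 the C1–C4 chain with C1 iodide, C2 silyl ether and C3 PMB ether | COc1ccc(CO[C@@H]([C@H](O[Si](C)(C)C(C)(C)C)CI)[C@H](C)C2(C)C=CC(=O)C=C2)cc1
A8 | alternative 3 | cis-fused bicyclic enone with C2 silyl ether, C3 PMB ether and cis C4/C5 methyls | COc1ccc(CO[C@H]2[C@H](O[Si](C)(C)C(C)(C)C)C[C@@H]3CC(=O)C=C[C@]3(C)[C@H]2C)cc1
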